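Follow the balance of the solid electrophile, the limiting reagent here: what was charged is still solid, dissolved, or reacted.

| flask | solid electrophile | nucleophile | free base | scavenger | time |
|---|---|---|---|---|---|
| Tuesday's | 0.40 M | 1.80 equiv | 0.800 equiv | 1.20 equiv | 6.0 h |
| Sunday's | 0.40 M | 1.80 equiv | 1.20 equiv | 1.20 equiv | 6.0 h |
| Saturday's | 0.40 M | 1.80 equiv | 1.80 equiv | 1.20 equiv | 6.0 h |

    electrophile + nucleophile → acid set free + product (k1 = 0.063 /M/min)
    nucleophile + acid set free ⇌ protonated nucleophile, settled at all times (K2 = 3600 /M)
    acid set free + free base ⇌ salt of the base (K3 = 350 /M, k3 = 0.41 /M/min)
    solid electrophile ⇌ electrophile, rate k4*(cs4 - [electrophile]) while solid is left; crystals form when [electrophile] > cs4 (cs4 = 13 mM, k4 = 0.038 /min)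
    nucleophile + acid set free ⇌ idle adduct, settled at all times (K5 = 0.64 /M)
    acid set free + scavenger → scavenged by-product (k6 = 4.9 /M/min)

- for acid set free the idle adduct is counted in
- as a solid, counted per litre of solution: solid electrophile
- at the start none of the solid electrophile is in solution
- what has only dissolved of solid electrophile counts as not reacted
- run time (Tuesday's): 6.0 h

* part of the solid electrophile that has reacted (what has only dissolved counts as not reacted) at the end, Tuesday's
* part of the solid electrophile that has reacted (what has only dissolved counts as not reacted) at the end, Sunday's
* part of the solid electrophile that has reacted (what has only dissolved counts as not reacted) at the end, Saturday's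
* what raising the equivalents of free base from its lowest to its highest value here does to the part of the solid electrophile that has reacted (what has only dissolved counts as not reacted) (changes below 5 percentage points count as none) (it rises / it falls / no change)

The solid must dissolve before it reacts, and dissolution passes at most 0.494 mM/min, its rate into a solution empty of electrophile. Over 6.0 h this ceiling comes to 44.5% of the charge, less than lies there, so solid remains in the three flasks. Dissolved electrophile is removed in the first step at a pseudo-first-order rate. Setting its removal equal to its dissolution gives flow = ceiling × c(nucleophile) / (c(nucleophile) + 0.603 M). That constant, the dissolution coefficient over the first step's rate constant, is the half-flow concentration: the free nucleophile at which the flow is half the ceiling, a half-saturation constant.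

Tuesday's flask starts at 0.720 M of nucleophile, which gives 0.269 mM/min. The dissolved electrophile needs about 12.0 min to reach its level, so the first pass yields 0.0935 M reacted.

The weak link is holding the nucleophile at its start. Each reacted electrophile consumes one nucleophile, and we charge a second for the acid set free, because at the charged amounts the nucleophile's pull, 2590, exceeds that of free base, 252, even on Saturday's. So we put the mean nucleophile over the run one reacted amount below the start, at 0.626 M. We take this one mean instead of stepping through time and get 0.0876 M, which is 21.9% for Tuesday's. The flow formula holds no free base, so we give Sunday's 21.9% and Saturday's 21.9%. Striking the second charge from the reckoning puts the mean at 0.673 M and the gain at 0.77 percentage points, less than the margin, so our call is no change.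

The forecast gives 22%, 22.05% and 22.1%, with no change, on the ground that “Dissolution limits this system”.

The simulation gives 21.9%, 21.9% and 21.9%, and no change, the shift being 0.0053 points.

In Tuesday's flask dissolution fed the first step while solid stood, 76.4% of the charge at 6.00 h, and the dissolved electrophile read 1.57% at 3.00 h and 1.68% at the end. Over those hours the free nucleophile fell from 0.720 M to 0.560 M, crossing the half-flow concentration, and at that level the flow formula gives 48.2% of the ceiling.

Saturday's recipe on 0.68 M of solid starts at 1.22 M of nucleophile, above the half-flow concentration. The first pass gives 0.116 M and the mean-nucleophile pass 16.5% of the charge. The simulated flask reads 16.5%.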